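**Retrosynthetic overview**

- The O5 angelate and the free O4–H are unveiled last. The C1 side chain comes from a C2≡C3 alkyne, hydrated regioselectively at C2, that is added as the (S)-but-3-yn-2-ol acetylide to a C1 cycloheptanone.
- The cis-fused γ-lactone (C7, C11) comes from cis-hydrogenation of a C7=C11 butenolide. The butenolide arises when an ester dienolate expels the C9–O bond of an 8-oxabicyclo[3.2.1]octene, so the bridge oxygen becomes lactone O6. The C10 methyl is put on the bicyclic ketone from its exo face.
- The oxabicycle comes from a (4+3) cycloaddition that forms C5–C6 and C9–C10: C5–C1–C10 is a 1-alkoxy-2-silyloxyallyl cation carrying an (S)-1-phenylethyl group, and C6–C9 are the ring carbons of methyl 2-(furan-3-yl)propanoate.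
- Ring order: the seven-membered carbocycle first (as the oxygen-bridged bicycle), the γ-lactone second.
- Feature used: the cycloheptane C1–C5–C6–C7–C8–C9–C10, in which carbonyl-level C1 lies between O-bearing C5 and methyl-bearing C10, and O6 sits on C6 next to C7 with its C11–C12 acid branch.

Key step: step 4

Atom numbers are those of the target: ring C1(OH), C5(OAng), C6(O), C7, C8, C9, C10(Me); chain C2(=O), C3, C4(OH); lactone C11(Me), C12(=O).

Assumption: the (S)-1-phenylethyl group is taken to induce the oxabicycle drawn (alkoxy-bearing carbon S, bridgeheads R). Should the opposite sense prevail, (R)-1-phenylethanol is used and nothing else changes, because the auxiliary is removed later.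

Remark: C11 is racemic in the furan ester and epimeric in the bicyclic intermediates; it becomes trigonal in the bridge-opening step and is set in the hydrogenation that follows.

**Step 1**
Reactants: 1 3-bromofuran; 2 1-methoxy-1-(trimethylsilyloxy)prop-1-ene
Product: 3 methyl 2-(furan-3-yl)propanoate (racemic)
Conditions: Pd(dba)2 (2 mol %), P(t-Bu)3 (4 mol %), ZnF2 (0.5 equiv), DMF, 80 °C
Reagents that add atoms: none
Why: Palladium-catalysed α-arylation of a silyl ketene acetal with zinc fluoride as activator couples the heteroaryl bromide under near-neutral conditions, which avoids ester self-condensation and furan metalation.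

**Step 2**
Reactants: 4 1,1-dimethoxyacetone; 5 (S)-1-phenylethanol
Product: 6 1-methoxy-1-[(S)-1-phenylethoxy]propan-2-one (both acetal epimers)
Conditions: 4 (3 equiv), PPTS (2 mol %), toluene, 60 °C, 5 Å molecular sieves (MeOH trap); Et3N
Reagents that add atoms: none
Why: Acid-catalysed transacetalisation driven by removal of methanol exchanges one methoxy group, and the benzylic C–O bond of 5 is not broken, so its configuration is kept.

**Step 3**
Reactants: 6 1-methoxy-1-[(S)-1-phenylethoxy]propan-2-one
Product: 7 triethyl({3-methoxy-3-[(S)-1-phenylethoxy]prop-1-en-2-yl}oxy)silane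
Conditions: LDA, THF, −78 °C; Et3SiCl, Et3N, −78 → 0 °C
Reagents that add atoms: chlorotriethylsilane, CC[Si](Cl)(CC)CC
Why: Kinetic enolisation of the methyl ketone (the acetal C–H is not removed) and O-silylation give the silyl enol ether that serves as the oxyallyl cation precursor.

**Step 4**
Reactants: 3 methyl 2-(furan-3-yl)propanoate; 7 triethyl({3-methoxy-3-[(S)-1-phenylethoxy]prop-1-en-2-yl}oxy)silane
Product: 8 methyl 2-{(1R,4S,5R)-3-oxo-4-[(S)-1-phenylethoxy]-8-oxabicyclo[3.2.1]oct-6-en-6-yl}propanoate (alkoxy group equatorial and trans to the oxygen bridge; both C11 epimers)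
Conditions: 3 (1.5 equiv), Me3SiOTf (10 mol %), CH2Cl2, −95 → −78 °C; pyridine quench
Reagents that add atoms: none
Why: Me3SiOTf removes methoxide from 7 to give a 1-alkoxy-2-(triethylsilyloxy)allyl cation, in essence an oxocarbenium ion conjugated with a silyl enol ether; furan C2 of 3, the α-carbon activated by the 3-alkyl group, attacks the oxocarbenium carbon (C5–C6), the enol ether terminus C10 then closes onto the furan-derived oxocarbenium carbon C9 (C9–C10), and the released silyl triflate carries the chain. The closest known reaction is the low-temperature (4+3) cycloaddition of furan itself with this class of chiral 1-phenylethoxy silyloxyallyl cations generated from α-keto acetal silyl enol ethers. The seven-membered carbocycle closes in the second bond formation as a 7-exo-trig (enol-endo) Mukaiyama-type attack on C9=O+, in the concerted limit a six-electron [4π+2π] addition, and the furan oxygen is left as the C6–O–C9 bridge. C6 and C9 are cis because the furan reacts suprafacially; C5 is set relative to them by the compact transition state of the W-shaped cation, which places the alkoxy group equatorial and trans to the bridge, and in the absolute sense by the (S)-1-phenylethyl group shielding one face of the cation. The step needs head-to-head regiochemistry (alkoxy terminus bonded to the furan carbon next to the side chain), which rests on the higher nucleophilicity of C2 in 3-alkylfurans meeting the more electrophilic oxocarbenium terminus, and it needs facial control, which rests on the auxiliary; the ester is inert to the catalytic Lewis acid.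

**Step 5**
Reactants: 8 the cycloadduct ketone
Product: 9 methyl 2-{2-methyl-3-oxo-4-[(S)-1-phenylethoxy]-8-oxabicyclo[3.2.1]oct-6-en-6-yl}propanoate (new methyl on C10 axial, cis to the oxygen bridge)
Conditions: LDA (1.05 equiv), THF, −78 °C; MeI, DMPU, −78 → −40 °C; NH4Cl (aq) at −40 °C
Reagents that add atoms: iodomethane, CI
Why: Kinetic enolate alkylation: the lithium enolate should form at the unhindered α′-methylene C10 (away from the alkoxy-bearing C5 and faster than at the hindered tertiary ester α-CH) and methyl iodide enters from the exo face syn to the oxygen bridge, giving the C10 methyl cis to the bridge oxygen as the target requires, while the remaining equatorial C10–H is poorly aligned for re-enolisation.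

**Step 6**
Reactants: 9 the methylated bicyclic ketone
Product: 10 methyl 2-{3-hydroxy-2-methyl-4-[(S)-1-phenylethoxy]-8-oxabicyclo[3.2.1]oct-6-en-6-yl}propanoate (endo alcohol expected)
Conditions: NaBH4, MeOH/CH2Cl2, −20 → 0 °C
Reagents that add atoms: none
Why: Borohydride reduction (the ester is untouched) masks C1 as a carbinol so that no ketone enolate can open the wrong bridge bond or lead on to a tropone in step 7; hydride is expected from the exo face, but the C1 configuration is irrelevant because C1 is re-oxidised in step 9.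

**Step 7**
Reactants: 10 the bicyclic alcohol
Product: 12 7-hydroxy-3,6-dimethyl-8-[(S)-1-phenylethoxy]-6,7,8,8a-tetrahydro-2H-cyclohepta[b]furan-2-one, via hydroxy dienoate 11 (not isolated)
Conditions: LDA (2.2 equiv), THF, −78 → 0 °C; AcOH; then PPTS (cat.), CH2Cl2, rt
Reagents that add atoms: none
Why: Proposed new method: after O1–H, LDA removes C11–H to give an ester dienolate (O–C12=C11–C7=C8) whose γ-carbon C8 is next to C9, so the allylic C9–O bridge bond is expelled in a vinylogous E1cB elimination driven by release of bicyclic strain and formation of the C11=C7–C8=C9 dienoate; only this bridge bond can break, because C6–O is not adjacent to a carbanionic carbon, and lithium held between the enolate oxygen and the bridge oxygen should keep the ester on the C6 side so that the freed O6 alkoxide lactonises to the butenolide; the closest known reaction types are the base-induced eliminative ring opening of oxabicyclic ketones and esters and the loss of a δ-oxygen from ester dienolates (δ-alkoxy enoate to dienoate).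

**Step 8**
Reactants: 12 the butenolide diene
Product: 13 7-hydroxy-3,6-dimethyl-8-[(S)-1-phenylethoxy]octahydro-2H-cyclohepta[b]furan-2-one (H-6, H-7 and H-11 all cis)
Conditions: H2 (60 bar), PtO2 (10 mol %), EtOAc, rt
Reagents that add atoms: none
Why: Heterogeneous cis-hydrogenation: the disubstituted C8=C9 bond is saturated first and the tetrasubstituted butenolide should then take up hydrogen on the face bearing H-6 (the other face is covered by C5 of the seven-membered ring), which sets H-7 and H-11 cis to H-6, and platinum in a neutral ester solvent is chosen because it cleaves benzylic ethers far more slowly than palladium.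

**Step 9**
Reactants: 13 the saturated lactone alcohol
Product: 14 3,6-dimethyl-8-[(S)-1-phenylethoxy]hexahydro-2H-cyclohepta[b]furan-2,7(3H)-dione (C1 ketone)
Conditions: Dess–Martin periodinane, pyridine, CH2Cl2, 0 °C → rt
Reagents that add atoms: none
Why: Dess–Martin oxidation under buffered, non-basic conditions returns the C1 ketone without epimerising C10 or C5 and without β-elimination of the C6 acyloxy group.

**Step 10**
Reactants: 15 (S)-but-3-yn-2-ol
Product: 16 (S)-tert-butyl(but-3-yn-2-yloxy)dimethylsilane
Conditions: TBSCl, imidazole, CH2Cl2, 0 °C → rt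
Reagents that add atoms: tert-butylchlorodimethylsilane, CC(C)(C)[Si](C)(C)Cl
Why: Standard silylation protects O4 so that it cannot be acylated in step 14, and the stereocentre is not touched.

**Step 11**
Reactants: 14 the C1 ketone; 16 (S)-tert-butyl(but-3-yn-2-yloxy)dimethylsilane
Product: 17 7-{(S)-3-[(tert-butyldimethylsilyl)oxy]but-1-yn-1-yl}-7-hydroxy-3,6-dimethyl-8-[(S)-1-phenylethoxy]octahydro-2H-cyclohepta[b]furan-2-one (C1–OH cis to the C10 methyl and to O6, alkynyl cis to O5)
Conditions: 16 (3 equiv), n-BuLi, THF, −78 °C; anhydrous CeCl3, −78 °C; then 14, −78 °C; NH4Cl (aq)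
Reagents that add atoms: none
Why: Alkynylcerium 1,2-addition (non-basic, so enolisation, loss of the β-acyloxy group and attack on the lactone should not compete): chelation of the metal between C1=O and the O5 ether holds O5 in the carbonyl plane, which turns the C10 methyl pseudo-axial on the lactone-bearing face, and the slim acetylide should add axially from the opposite face, cis to O5 and trans to the C10 methyl and O6.

**Step 12**
Reactants: 17 the tertiary propargylic alcohol
Product: 19 7-{(S)-3-[(tert-butyldimethylsilyl)oxy]butanoyl}-7-hydroxy-3,6-dimethyl-8-[(S)-1-phenylethoxy]octahydro-2H-cyclohepta[b]furan-2-one, via spiro cyclic carbonate 18 (not isolated)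
Conditions: AgOAc (10 mol %), DBU (1 equiv), CO2 (10 bar), MeCN, rt; then H2O, rt
Reagents that add atoms: carbon dioxide, O=C=O (its oxygen ends on C2); water, O (hydrolyses the carbonate and returns CO2)
Why: Silver-catalysed carboxylative cyclisation of the tertiary propargylic alcohol (the carbonate oxygen attacks the activated alkyne 5-exo-dig at C2) fixes the new oxygen on C2 and not on C3, and hydrolysis of the enol carbonate with loss of CO2 gives the α-hydroxy ketone, a CO2-mediated regioselective alkyne hydration.

**Step 13**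
Reactants: 19 the α-hydroxy ketone
Product: 20 7-{(S)-3-[(tert-butyldimethylsilyl)oxy]butanoyl}-7,8-dihydroxy-3,6-dimethyloctahydro-2H-cyclohepta[b]furan-2-one
Conditions: H2 (1 bar), Pd(OH)2/C, EtOAc, rt
Reagents that add atoms: none
Why: Hydrogenolysis of the benzylic ether removes the auxiliary as ethylbenzene; no alkene or alkyne remains, and the aliphatic ketone, the lactone and the silyl ether are inert in ethyl acetate.

**Step 14**
Reactants: 20 the C1,C5-diol; 21 angelic acid
Product: 23 7-{(S)-3-[(tert-butyldimethylsilyl)oxy]butanoyl}-7-hydroxy-3,6-dimethyl-2-oxooctahydro-2H-cyclohepta[b]furan-8-yl (Z)-2-methylbut-2-enoate, via mixed anhydride 22 (not isolated)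
Conditions: 21, 2,4,6-trichlorobenzoyl chloride, Et3N, toluene, rt; then 20, toluene, 75 °C
Reagents that add atoms: none
Why: Yamaguchi-type esterification through the angelic 2,4,6-trichlorobenzoic mixed anhydride, run without a nucleophilic catalyst, acylates the secondary C5 hydroxyl without Z-to-E isomerisation to the tiglate; the tertiary C1 hydroxyl is too hindered to react and O4 is silylated.

**Step 15**
Reactants: 23 the O4-silylated angelate
Product: 24 CNP0321985.2, (3R,3aS,6S,7S,8S,8aR)-7-hydroxy-7-[(S)-3-hydroxybutanoyl]-3,6-dimethyl-2-oxooctahydro-2H-cyclohepta[b]furan-8-yl (Z)-2-methylbut-2-enoate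
Conditions: HF·pyridine, pyridine, THF, 0 °C → rt
Reagents that add atoms: none
Why: Fluoride cleavage of the silyl ether with buffered HF·pyridine is mild enough to spare the angelate geometry, the β-hydroxy ketone (no retro-aldol or dehydration) and the lactone.

**Compound list**

1 | 3-bromofuran | Brc1ccoc1 | starting material
2 | 1-methoxy-1-(trimethylsilyloxy)prop-1-ene (E/Z mixture) | CC=C(OC)O[Si](C)(C)C | starting material
3 | methyl 2-(furan-3-yl)propanoate (racemic) | COC(=O)C(C)c1ccoc1 | intermediate
4 | 1,1-dimethoxyacetone | CC(=O)C(OC)OC | starting material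
5 | (S)-1-phenylethanol | C[C@H](O)c1ccccc1 | starting material
6 | 1-methoxy-1-[(S)-1-phenylethoxy]propan-2-one (acetal epimers) | CC(=O)C(OC)O[C@@H](C)c1ccccc1 | intermediate
7 | triethyl({3-methoxy-3-[(S)-1-phenylethoxy]prop-1-en-2-yl}oxy)silane | C=C(O[Si](CC)(CC)CC)C(OC)O[C@@H](C)c1ccccc1 | intermediate
8 | methyl 2-{(1R,4S,5R)-3-oxo-4-[(S)-1-phenylethoxy]-8-oxabicyclo[3.2.1]oct-6-en-6-yl}propanoate (C11 epimers) | C[C@@H](c1ccccc1)O[C@H]1[C@@H]2O[C@@H](C=C2C(C)C(=O)OC)CC1=O | intermediate
9 | methyl 2-{2-methyl-3-oxo-4-[(S)-1-phenylethoxy]-8-oxabicyclo[3.2.1]oct-6-en-6-yl}propanoate (2-methyl cis to the oxygen bridge; C11 epimers) | C[C@@H](c1ccccc1)O[C@H]1[C@@H]2O[C@@H](C=C2C(C)C(=O)OC)[C@H](C)C1=O | intermediate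
10 | methyl 2-{3-hydroxy-2-methyl-4-[(S)-1-phenylethoxy]-8-oxabicyclo[3.2.1]oct-6-en-6-yl}propanoate (endo alcohol; C11 epimers) | C[C@@H](c1ccccc1)O[C@H]1[C@@H]2O[C@@H](C=C2C(C)C(=O)OC)[C@H](C)[C@H]1O | intermediate
11 | methyl (2Z)-2-{5,7-dihydroxy-4-methyl-6-[(S)-1-phenylethoxy]cyclohept-2-en-1-ylidene}propanoate | C[C@@H](c1ccccc1)O[C@H]1[C@H](O)/C(=C(/C)C(=O)OC)C=C[C@H](C)[C@H]1O | intermediate
12 | 7-hydroxy-3,6-dimethyl-8-[(S)-1-phenylethoxy]-6,7,8,8a-tetrahydro-2H-cyclohepta[b]furan-2-one | C[C@@H](c1ccccc1)O[C@H]1[C@@H]2OC(=O)C(C)=C2C=C[C@H](C)[C@H]1O | intermediate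
13 | 7-hydroxy-3,6-dimethyl-8-[(S)-1-phenylethoxy]octahydro-2H-cyclohepta[b]furan-2-one (H-3, H-3a, H-8a cis) | C[C@@H](c1ccccc1)O[C@H]1[C@@H]2OC(=O)[C@H](C)[C@@H]2CC[C@H](C)[C@H]1O | intermediate
14 | 3,6-dimethyl-8-[(S)-1-phenylethoxy]hexahydro-2H-cyclohepta[b]furan-2,7(3H)-dione | C[C@@H](c1ccccc1)O[C@H]1[C@@H]2OC(=O)[C@H](C)[C@@H]2CC[C@H](C)C1=O | intermediate
15 | (S)-but-3-yn-2-ol | C#C[C@H](C)O | starting material
16 | (S)-tert-butyl(but-3-yn-2-yloxy)dimethylsilane | C#C[C@H](C)O[Si](C)(C)C(C)(C)C | intermediate
17 | 7-{(S)-3-[(tert-butyldimethylsilyl)oxy]but-1-yn-1-yl}-7-hydroxy-3,6-dimethyl-8-[(S)-1-phenylethoxy]octahydro-2H-cyclohepta[b]furan-2-one | C[C@@H](c1ccccc1)O[C@H]1[C@@H]2OC(=O)[C@H](C)[C@@H]2CC[C@H](C)[C@@]1(O)C#C[C@H](C)O[Si](C)(C)C(C)(C)C | intermediate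
18 | spiro (Z)-4-alkylidene-1,3-dioxolan-2-one at C1 (O1–C(=O)–O–C2=C3H) | C[C@@H](c1ccccc1)O[C@H]1[C@@H]2OC(=O)[C@H](C)[C@@H]2CC[C@H](C)[C@]13OC(=O)O/C3=C\[C@H](C)O[Si](C)(C)C(C)(C)C | intermediate
19 | 7-{(S)-3-[(tert-butyldimethylsilyl)oxy]butanoyl}-7-hydroxy-3,6-dimethyl-8-[(S)-1-phenylethoxy]octahydro-2H-cyclohepta[b]furan-2-one | C[C@@H](c1ccccc1)O[C@H]1[C@@H]2OC(=O)[C@H](C)[C@@H]2CC[C@H](C)[C@@]1(O)C(=O)C[C@H](C)O[Si](C)(C)C(C)(C)C | intermediate
20 | 7-{(S)-3-[(tert-butyldimethylsilyl)oxy]butanoyl}-7,8-dihydroxy-3,6-dimethyloctahydro-2H-cyclohepta[b]furan-2-one | O[C@H]1[C@@H]2OC(=O)[C@H](C)[C@@H]2CC[C@H](C)[C@@]1(O)C(=O)C[C@H](C)O[Si](C)(C)C(C)(C)C | intermediate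
21 | angelic acid, (Z)-2-methylbut-2-enoic acid | C/C=C(/C)C(=O)O | starting material
22 | angelic 2,4,6-trichlorobenzoic anhydride | C/C=C(/C)C(=O)OC(=O)c1c(Cl)cc(Cl)cc1Cl | intermediate
23 | O4-tert-butyldimethylsilyl ether of the target | C/C=C(/C)C(=O)O[C@H]1[C@@H]2OC(=O)[C@H](C)[C@@H]2CC[C@H](C)[C@@]1(O)C(=O)C[C@H](C)O[Si](C)(C)C(C)(C)C | intermediate
24 | CNP0321985.2 | C/C=C(/C)C(=O)O[C@H]1[C@@H]2OC(=O)[C@H](C)[C@@H]2CC[C@H](C)[C@@]1(O)C(=O)C[C@H](C)O | target

**Step count**

Total: 15 steps. Longest linear sequence: 13 steps (steps 2–9 and 11–15, from 1,1-dimethoxyacetone).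

**Steps most likely to fail**

Step 7 (proposed new method). The dienolate may simply be reprotonated without expelling the bridge oxygen, the new C7=C11 bond may form with the ester turned away from O6 so that lactonisation stalls, or excess base may reach C10 through the dienoate and scramble it. The fallback uses known chemistry only, sets out from 8 and comes back at 14. The ketone of 8 is enolised toward the unsubstituted C10 and the C9–O bond is expelled by the established silyl triflate/amine opening of 8-oxabicyclo[3.2.1]oct-6-en-3-ones (Me3SiOTf, Et3N, CH2Cl2, −78 → 0 °C, short contact to avoid further loss of silanol to a tropone). This gives methyl 2-{5-oxo-6-[(S)-1-phenylethoxy]-7-(trimethylsilyloxy)cyclohepta-1,3-dien-1-yl}propanoate F1. HF·pyridine removes the silyl group and the freed O6 lactonises to 3-methyl-8-[(S)-1-phenylethoxy]-8,8a-dihydro-2H-cyclohepta[b]furan-2,7(3H)-dione F2. Et3N moves the C7=C8 bond into conjugation with the lactone, giving the butenolide enone 3-methyl-8-[(S)-1-phenylethoxy]-8,8a-dihydro-2H-cyclohepta[b]furan-2,7(4H)-dione F3. Hydrogenation over PtO2 as in step 8 saturates C9=C10 and the butenolide to 3-methyl-8-[(S)-1-phenylethoxy]hexahydro-2H-cyclohepta[b]furan-2,7(3H)-dione F4. Kinetic enolisation at C10 (LDA, −78 °C) and methylation trans to the C5 alkoxy group then gives 14.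

Step 4. The cation may attack furan C5 instead of C2, which would put the side chain next to C9 and later break the wrong bridge bond, or the auxiliary may give poor facial control. The fallback sets out from 7 and 1 and comes back at 9. 3-Bromofuran, whose small halogen directs electrophiles to C2, is used as the four-carbon partner under the conditions of step 4 to give 6-bromo-4-[(S)-1-phenylethoxy]-8-oxabicyclo[3.2.1]oct-6-en-3-one F5. Exo-methylation at C10 (LDA, MeI), now without any competing ester proton, gives 6-bromo-2-methyl-4-[(S)-1-phenylethoxy]-8-oxabicyclo[3.2.1]oct-6-en-3-one F6. The propanoate is then attached to the vinyl bromide by the coupling of step 1 (Pd(dba)2, P(t-Bu)3, ZnF2, 2, DMF), which delivers 9. This fallback also removes the ketone-versus-ester chemoselectivity question of step 5.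

Step 8. The tetrasubstituted butenolide may take up hydrogen too slowly, and at the pressure needed the benzylic ether may be cleaved or the phenyl ring saturated. The fallback sets out from 12 and comes back at 13. The disubstituted C8=C9 bond alone is saturated (H2, 1 bar, Pd/C poisoned with Ph2S, EtOAc) to give 7-hydroxy-3,6-dimethyl-8-[(S)-1-phenylethoxy]-4,5,6,7,8,8a-hexahydro-2H-cyclohepta[b]furan-2-one F7. Conjugate reduction (NaBH4, NiCl2·6H2O, MeOH, 0 °C) delivers hydride to C7 on the H-6 face and gives the cis-fused lactone as a C11 epimer mixture, 7-hydroxy-3,6-dimethyl-8-[(S)-1-phenylethoxy]octahydro-2H-cyclohepta[b]furan-2-one (C3 unassigned) F8. Enolisation (LDA, 2.2 equiv, −78 °C) and kinetic protonation on the convex face with a hindered phenol then place the C11 methyl endo and give 13.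

**Further compounds**

F1 | step 7 | methyl 2-{5-oxo-6-[(S)-1-phenylethoxy]-7-(trimethylsilyloxy)cyclohepta-1,3-dien-1-yl}propanoate | C[C@@H](c1ccccc1)O[C@H]1[C@H](O[Si](C)(C)C)C(C(C)C(=O)OC)=CC=CC1=O
F2 | step 7 | 3-methyl-8-[(S)-1-phenylethoxy]-8,8a-dihydro-2H-cyclohepta[b]furan-2,7(3H)-dione | C[C@@H](c1ccccc1)O[C@H]1[C@@H]2OC(=O)C(C)C2=CC=CC1=O
F3 | step 7 | 3-methyl-8-[(S)-1-phenylethoxy]-8,8a-dihydro-2H-cyclohepta[b]furan-2,7(4H)-dione | C[C@@H](c1ccccc1)O[C@H]1[C@@H]2OC(=O)C(C)=C2CC=CC1=O
F4 | step 7 | 3-methyl-8-[(S)-1-phenylethoxy]hexahydro-2H-cyclohepta[b]furan-2,7(3H)-dione | C[C@@H](c1ccccc1)O[C@H]1[C@@H]2OC(=O)[C@H](C)[C@@H]2CCCC1=O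
F5 | step 4 | 6-bromo-4-[(S)-1-phenylethoxy]-8-oxabicyclo[3.2.1]oct-6-en-3-one | C[C@@H](c1ccccc1)O[C@H]1[C@@H]2O[C@@H](C=C2Br)CC1=O
F6 | step 4 | 6-bromo-2-methyl-4-[(S)-1-phenylethoxy]-8-oxabicyclo[3.2.1]oct-6-en-3-one | C[C@@H](c1ccccc1)O[C@H]1[C@@H]2O[C@@H](C=C2Br)[C@H](C)C1=O
F7 | step 8 | 7-hydroxy-3,6-dimethyl-8-[(S)-1-phenylethoxy]-4,5,6,7,8,8a-hexahydro-2H-cyclohepta[b]furan-2-one | C[C@@H](c1ccccc1)O[C@H]1[C@@H]2OC(=O)C(C)=C2CC[C@H](C)[C@H]1O
F8 | step 8 | 7-hydroxy-3,6-dimethyl-8-[(S)-1-phenylethoxy]octahydro-2H-cyclohepta[b]furan-2-one (C3 epimers) | C[C@@H](c1ccccc1)O[C@H]1[C@@H]2OC(=O)C(C)[C@@H]2CC[C@H](C)[C@H]1O
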